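(The numbers in the tables are simulated for substances that don't exist, noise included.)

The delta run gets to the end of its partner sooner than the gamma run: at 6.6 min the delta run holds 0.117 M of product from 0.120 M of partner, and the gamma run holds 0.274 M from 0.480 M. So I rank the flasks by how fast each goes through its limiting reagent, which is the partner in each flask of my ladder.

in all of them: free catalyst 0.0180 M

| charge | substrate | partner | time |
|---|---|---|---|
| gamma | 0.600 M | 0.480 M |  |
| delta | 0.240 M | 0.120 M |  |
| epsilon | 0.600 M | 0.720 M |  |
| eta | 1.80 M | 0.480 M |  |
| theta | 0.200 M | 0.160 M | 9.5 min |

| run | time / min | [product] / M |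
|---|---|---|
| gamma run | 0.72 | 0.029 |
| gamma run | 2.2 | 0.087 |
| gamma run | 4.2 | 0.176 |
| gamma run | 6.6 | 0.274 |
| gamma run | 9.5 | 0.384 |
| delta run | 0.72 | 0.008 |
| delta run | 2.2 | 0.053 |
| delta run | 4.2 | 0.088 |
| delta run | 6.6 | 0.117 |
| delta run | 9.5 | 0.122 |
| epsilon run | 0.72 | 0.028 |
| epsilon run | 2.2 | 0.094 |
| epsilon run | 4.2 | 0.182 |
| epsilon run | 6.6 | 0.271 |
| epsilon run | 9.5 | 0.385 |
| eta run | 0.72 | 0.019 |
| eta run | 2.2 | 0.035 |
| eta run | 4.2 | 0.052 |
| eta run | 6.6 | 0.098 |
| eta run | 9.5 | 0.138 |

(standard deviation of a reading: 0.006 M)

- Overall: substrate + partner -> product, with free catalyst as catalyst.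
- Constant volume, constant temperature.
- The analysis sees a species whether free or bound.
- An order is taken over about fifteen percent of the charge, up and down.

- order of the initial rate in [partner], near the charge of the gamma run, the rate being that where two percent of its substrate are product
- order of the initial rate in [substrate], near the charge of the gamma run, the rate being that where two percent of its substrate are product (one fixed amount of product, the same in the runs compared)
- the delta run starts with 0.360 M less of substrate and of partner than the gamma run, and with no product. Compared where both hold the same amount of substrate, once fifteen percent of what the delta run was charged with has turned into product, is the delta run faster, slower or alike (within a tenth)?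
- product in the theta run at 9.5 min, as a share of the substrate charged

Between its first two readings the delta run makes product at 0.0304 M min⁻¹, with a scatter of 0.00573 M min⁻¹. Its partner charge over that rate gives 3.95 min. This quotient, the partner charged divided by a measured rate of product, is what I call the emptying time. For the gamma and eta runs I take the mean rate from the start to the last reading. For the theta run I borrow the delta rate, since the delta run then holds 0.209 M of substrate, close to the theta charge of 0.200 M. The partner differs, and I assume that matters little: the gamma and epsilon runs, both charged with 0.600 M of substrate but with 0.480 M and 0.720 M of partner, end at 0.384 M and 0.385 M.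

| Run | Partner charged | Rate | Emptying time |
|---|---|---|---|
| delta | 0.120 M | 0.0304 M min⁻¹ | 3.95 min |
| theta | 0.160 M | 0.0304 M min⁻¹ | 5.26 min |
| gamma | 0.480 M | 0.0404 M min⁻¹ | 11.9 min |
| eta | 0.480 M | 0.0145 M min⁻¹ | 33.0 min |

On the top rung, the delta run at 6.6 min has passed 1.67 emptying times and has turned 97.5% of its partner. On the lower rungs, the gamma run at 9.5 min stands at 0.798 emptying times with 0.0960 M of partner left, and the eta run stands at 0.288. The theta run reaches 1.81 emptying times at 9.5 min, a little past the delta point. I therefore give the theta run the delta share of its partner, which makes 78.0% of its substrate, give or take 4.00%.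

The forecast gives 0.05 for the order in partner, −0.7 for the order in substrate, slower for the delta run, and 70% for the theta run, reasoning that “Theta should resemble delta”. We lean on the same run, but my share for the theta run is higher.

The flask gives 0.10 for the order in partner, −0.24 for the order in substrate, alike for the delta run, and 77.4% for the theta run.

    free catalyst + substrate ⇌ catalyst-substrate complex, settled at all times (5.740 M⁻¹)
    free catalyst + partner ⇌ catalyst-reagent complex, settled at all times (10.80 M⁻¹)
    catalyst-substrate complex + catalyst-reagent complex → product + 2 free catalyst (960.0 M⁻¹ min⁻¹)
    catalyst-substrate complex + substrate ⇌ doubly bound catalyst, settled at all times (0.9130 M⁻¹)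

The theta run at 9.5 min holds 0.155 M of product, which is 96.8% of its partner, after 1.81 emptying times. Near the gamma charge, the association of catalyst-substrate complex with substrate to doubly bound catalyst turns the order in substrate from 0.29 to −0.24, yet it makes no difference to the theta share. The eta run, at 0.015 M min⁻¹, has an emptying time of 32.0 min, and it reaches 0.450 M of product, 93.8% of its partner, at 50.0 min, after 1.56 emptying times.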